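**Retrosynthetic overview**
1. Target 31 ⇐ deca-O-benzyl dimer 30 (one hydrogenolysis); 30 ⇐ anti bromo alcohol 29 by closing ring C of the upper (C6'-linked) flavan at O1–C8a.
2. Feature used: O1–C8a is an aryl ether to a ring A carbon with a single ortho substituent (C4a) and both ring A oxygens (C5, C7) meta to it. The pyran can therefore be closed at oxygen, by C–O coupling of the C2 hydroxyl with a C8a bromide, after C2 and C3 are set. O3 is carried as a benzyl ether, which cannot migrate to the neighbouring C2 alkoxide and falls in the final hydrogenolysis.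
3. 29 ⇐ ketone 28 (chelation-controlled reduction sets C2) ⇐ aryllithium from biaryl bromide 25 + Weinreb amide 15 (C1'–C2 bond).
4. 25 ⇐ Suzuki coupling (C6'–C8 bond) of catechin 8-boronate 22 with bromoiodoarene 24; 15 ⇐ Evans glycolate alkylation of imide 9 with benzylic bromide 5 (C3–C4 bond, sets C3).
5. Ring order: rings A, B and C of the lower unit come intact from (+)-catechin, rings A and B of the upper unit are bought as arenes, and ring C of the upper unit is the only ring formed (step 16).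

Key step: step 16

Remark: the C6'–C8 biaryl axis carries no descriptor in the target, so rotation about it is taken as unrestricted; intermediates from 25 onwards may appear as rotamer mixtures that converge on the one target.

**Step 1**
Reactants: 1 1,3-bis(benzyloxy)-5-bromobenzene
Product: 3 2,4-bis(benzyloxy)-6-bromobenzaldehyde, via iminium chloride 2 (not isolated)
Conditions: POCl3, DMF, 0 → 75 °C; then ice/H2O
Reagents that add atoms: N,N-dimethylformamide CN(C)C=O; water O
Why: Vilsmeier–Haack formylation should go at the position between Br and OBn (ortho and para to the two ether oxygens) in preference to the more crowded position flanked by two benzyloxy groups, as is usual for 1-bromo-3,5-dialkoxybenzenes, and iminium 2 is hydrolysed on work-up.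

**Step 2**
Reactants: 3 2,4-bis(benzyloxy)-6-bromobenzaldehyde
Product: 4 [2,4-bis(benzyloxy)-6-bromophenyl]methanol
Conditions: NaBH4, THF/MeOH, 0 °C
Reagents that add atoms: none
Why: Borohydride reduction of an aryl aldehyde, to which the aryl bromide and benzyl ethers are inert.

**Step 3**
Reactants: 4 [2,4-bis(benzyloxy)-6-bromophenyl]methanol
Product: 5 1,5-bis(benzyloxy)-3-bromo-2-(bromomethyl)benzene
Conditions: PBr3, Et2O, 0 °C; NaHCO3 wash, used crude at once
Reagents that add atoms: phosphorus tribromide BrP(Br)Br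
Why: Alcohol-to-bromide conversion with PBr3 (SN2 on the phosphite ester); the electron-rich benzylic bromide is labile and is therefore taken on without chromatography.

**Step 4**
Reactants: 6 (R)-4-benzyl-1,3-oxazolidin-2-one; 7 (benzyloxy)acetyl chloride
Product: 9 (R)-4-benzyl-3-[(benzyloxy)acetyl]-1,3-oxazolidin-2-one, via lithium oxazolidinide 8 (not isolated)
Conditions: n-BuLi, THF, −78 °C; then 7, −78 → 0 °C
Reagents that add atoms: none
Why: N-acylation of the lithiated oxazolidinone with an acid chloride, the standard preparation of Evans glycolyl imides.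

**Step 5**
Reactants: 9 (R)-4-benzyl-3-[(benzyloxy)acetyl]-1,3-oxazolidin-2-one (in excess); 5 1,5-bis(benzyloxy)-3-bromo-2-(bromomethyl)benzene
Product: 11 (R)-4-benzyl-3-{(2S)-2-(benzyloxy)-3-[2,4-bis(benzyloxy)-6-bromophenyl]propanoyl}-1,3-oxazolidin-2-one, via sodium enolate 10 (not isolated)
Conditions: NaN(SiMe3)2, THF, −78 °C; then 5, −78 → −40 °C
Reagents that add atoms: none
Why: Evans asymmetric alkylation (glycolate variant): the chelated (Z)-sodium enolate 10 should be alkylated by the reactive benzylic bromide on the face opposite the C4 benzyl group of the (R)-auxiliary, which sets the (S) centre that becomes C3 of the upper flavan.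

**Step 6**
Reactants: 11 the alkylated imide
Product: 13 (2S)-2-(benzyloxy)-3-[2,4-bis(benzyloxy)-6-bromophenyl]propanoic acid, via lithium percarboxylate 12 (not isolated)
Conditions: LiOH, H2O2, THF/H2O, 0 °C; then Na2SO3; then 1 M HCl
Reagents that add atoms: hydrogen peroxide OO
Why: Hydroperoxide cleavage of an Evans imide: LiOOH attacks the exocyclic carbonyl selectively, percarboxylate 12 is reduced by Na2SO3 to the acid, the α-alkoxy centre should not epimerise at 0 °C, and the auxiliary is recovered.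

**Step 7**
Reactants: 13 the (2S)-acid
Product: 15 (2S)-2-(benzyloxy)-3-[2,4-bis(benzyloxy)-6-bromophenyl]-N-methoxy-N-methylpropanamide, via acyl imidazole 14 (not isolated)
Conditions: 1,1'-carbonyldiimidazole, CH2Cl2, rt; then MeNHOMe·HCl, rt
Reagents that add atoms: N,O-dimethylhydroxylamine hydrochloride CNOC.Cl
Why: Weinreb amide formation through the acyl imidazole, an activation under which an α-alkoxy acid has no low-energy racemisation path.

**Step 8**
Reactants: 16 (+)-catechin
Product: 17 5,7,3',4'-tetra-O-benzyl-(+)-catechin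
Conditions: BnBr, K2CO3, DMF, 0 °C → rt
Reagents that add atoms: benzyl bromide BrCc1ccccc1
Why: Williamson etherification in which K2CO3 deprotonates only the four phenols, so the secondary C3 hydroxyl stays free and the C2 and C3 centres are not exposed to strong base while phenoxides are present.

**Step 9**
Reactants: 17 5,7,3',4'-tetra-O-benzyl-(+)-catechin
Product: 19 3,5,7,3',4'-penta-O-benzyl-(+)-catechin, via sodium alkoxide 18 (not isolated)
Conditions: NaH, BnBr, Bu4NI (cat.), THF/DMF, 0 °C → rt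
Reagents that add atoms: benzyl bromide BrCc1ccccc1
Why: Williamson etherification of the secondary alkoxide 18, with no remaining acidic site that could open ring C.

**Step 10**
Reactants: 19 3,5,7,3',4'-penta-O-benzyl-(+)-catechin
Product: 20 8-bromo-3,5,7,3',4'-penta-O-benzyl-(+)-catechin
Conditions: NBS (1 equiv), CH2Cl2, −40 → 0 °C
Reagents that add atoms: N-bromosuccinimide O=C1CCC(=O)N1Br
Why: Electrophilic aromatic bromination, in which C8 is the most nucleophilic ring A position of 5,7-dialkoxyflavans and one equivalent of NBS at low temperature should leave C6 and ring B untouched.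

**Step 11**
Reactants: 20 8-bromo-3,5,7,3',4'-penta-O-benzyl-(+)-catechin
Product: 22 3,5,7,3',4'-penta-O-benzyl-(+)-catechin-8-boronic acid pinacol ester, via 8-lithio species 21 (not isolated)
Conditions: n-BuLi, THF, −78 °C; then i-PrOBpin, −78 °C → rt; then H2O
Reagents that add atoms: 2-isopropoxy-4,4,5,5-tetramethyl-1,3,2-dioxaborolane CC(C)OB1OC(C)(C)C(C)(C)O1
Why: Bromine–lithium exchange followed by borylation; the exchange at −78 °C should be much faster than benzylic deprotonation of the ethers, and the C2 and C3 centres are not involved.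

**Step 12**
Reactants: 23 1,2-bis(benzyloxy)-4-bromobenzene
Product: 24 1,2-bis(benzyloxy)-4-bromo-5-iodobenzene
Conditions: N-iodosuccinimide, CF3CO2H (cat.), MeCN, rt
Reagents that add atoms: N-iodosuccinimide O=C1CCC(=O)N1I
Why: Electrophilic aromatic iodination para to the C2 benzyloxy group and ortho to bromine, the usual 4,5-substitution pattern of 1,2-dialkoxybenzenes.

**Step 13**
Reactants: 22 the catechin 8-boronate; 24 1,2-bis(benzyloxy)-4-bromo-5-iodobenzene (slight excess)
Product: 25 8-[4,5-bis(benzyloxy)-2-bromophenyl]-3,5,7,3',4'-penta-O-benzyl-(+)-catechin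
Conditions: Pd(PPh3)4 (5 mol%), K3PO4, dioxane/H2O (10:1), 90 °C
Reagents that add atoms: none
Why: Suzuki–Miyaura coupling forms the C6'–C8 biaryl bond; zerovalent palladium inserts into C–I far faster than into C–Br, and the bromide of the product is shielded by the new ortho aryl group, so it should survive for step 14.

**Step 14**
Reactants: 25 the biaryl bromide; 15 the Weinreb amide
Product: 28 (2S)-2-(benzyloxy)-3-[2,4-bis(benzyloxy)-6-bromophenyl]-1-{4,5-bis(benzyloxy)-2-[penta-O-benzylcatechin-8-yl]phenyl}propan-1-one, via aryllithium 26 (not isolated), via tetrahedral lithium adduct 27 (not isolated)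
Conditions: n-BuLi (1.0 equiv), THF, −78 °C; then 15, −78 → −40 °C; then H2O
Reagents that add atoms: none
Why: Weinreb ketone synthesis: bromine–lithium exchange gives 26, which adds to the amide to give the chelated adduct 27 that collapses to the ketone only on quench, so over-addition and α-epimerisation are not expected, and acylation at −78 °C should outrun exchange with the aryl bromide of 15.

**Step 15**
Reactants: 28 the α-benzyloxy ketone
Product: 29 (1R,2S)-2-(benzyloxy)-3-[2,4-bis(benzyloxy)-6-bromophenyl]-1-{4,5-bis(benzyloxy)-2-[penta-O-benzylcatechin-8-yl]phenyl}propan-1-ol (anti)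
Conditions: Zn(BH4)2, Et2O/CH2Cl2, −30 → 0 °C; then H2O
Reagents that add atoms: none
Why: Chelation-controlled (Cram chelate) reduction: zinc bridges the ketone oxygen and the α-benzyloxy oxygen and hydride is delivered to the face that carries the α-hydrogen, which should give the anti (1R,2S) alcohol, the future 2R centre.

**Step 16**
Reactants: 29 the anti bromo alcohol
Product: 30 deca-O-benzyl ether of the target (3,5,7,3',4'-penta-O-benzylcatechin-(6'→8)-3,5,7,3',4'-penta-O-benzylcatechin)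
Conditions: CuI (20 mol%), 3,4,7,8-tetramethyl-1,10-phenanthroline (40 mol%), Cs2CO3, toluene, 110 °C, Ar
Reagents that add atoms: none
Why: Cs2CO3 turns the only free hydroxyl of 29 (C2–OH) into an alkoxide that binds the phenanthroline-ligated monovalent copper centre; the C8a–Br bond of ring A then adds oxidatively to give a trivalent copper aryl alkoxide, and reductive elimination forms O1–C8a and returns monovalent copper. The closest known reaction type is the Ullmann-type copper-catalysed intramolecular O-arylation of secondary alcohols by aryl bromides, which gives chromans and 2-arylchromans. Ring C closes in a six-membered mode (6-exo at the aryl carbon) through a seven-membered cupracycle. No stereocentre is created: the bonds at C2 and C3 are not touched, so the (1R,2S) anti arrangement from step 15 becomes the 2,3-trans (2R,3S) pyran with the C2 aryl group and the C3 benzyloxy group both equatorial. The step needs arylation of the C2 oxygen at one site only, and this is secured because 29 holds one free hydroxyl and one aryl bromide, O3 is a benzyl ether that can neither close the five-membered dihydrobenzofuran nor migrate, and C8a has a single ortho substituent with both ring A ethers meta, so it is neither crowded nor deactivated by resonance donation. Because the new bond is made at the aryl carbon, the ionisation-prone C2–O bond is never broken.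

**Step 17**
Reactants: 30 the deca-O-benzyl dimer
Product: 31 target, (+)-catechin-(6'→8)-(+)-catechin
Conditions: H2 (1 atm), Pd(OH)2/C, THF/MeOH/H2O, rt; filtration, Sephadex LH-20
Reagents that add atoms: none
Why: Catalytic hydrogenolysis should cleave all ten benzyl ethers under neutral conditions, under which the flavan C2–O1 bonds and the four stereocentres are not affected.

**Compound list**
1 | 1,3-bis(benzyloxy)-5-bromobenzene | Brc1cc(OCc2ccccc2)cc(OCc2ccccc2)c1 | starting material
2 | [2,4-bis(benzyloxy)-6-bromophenyl]methylidene(dimethyl)iminium chloride | C[N+](C)=Cc1c(Br)cc(OCc2ccccc2)cc1OCc1ccccc1.[Cl-] | intermediate (not isolated)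
3 | 2,4-bis(benzyloxy)-6-bromobenzaldehyde | O=Cc1c(Br)cc(OCc2ccccc2)cc1OCc1ccccc1 | intermediate
4 | [2,4-bis(benzyloxy)-6-bromophenyl]methanol | OCc1c(Br)cc(OCc2ccccc2)cc1OCc1ccccc1 | intermediate
5 | 1,5-bis(benzyloxy)-3-bromo-2-(bromomethyl)benzene | BrCc1c(Br)cc(OCc2ccccc2)cc1OCc1ccccc1 | intermediate
6 | (R)-4-benzyl-1,3-oxazolidin-2-one | O=C1OC[C@@H](Cc2ccccc2)N1 | starting material
7 | (benzyloxy)acetyl chloride | O=C(Cl)COCc1ccccc1 | starting material
8 | N-lithio-(R)-4-benzyl-1,3-oxazolidin-2-one | O=C1OC[C@@H](Cc2ccccc2)N1[Li] | intermediate (not isolated)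
9 | (R)-4-benzyl-3-[(benzyloxy)acetyl]-1,3-oxazolidin-2-one | O=C1OC[C@@H](Cc2ccccc2)N1C(=O)COCc1ccccc1 | intermediate
10 | sodium (Z)-enolate of 9 | O=C1OC[C@@H](Cc2ccccc2)N1/C(O[Na])=C/OCc1ccccc1 | intermediate (not isolated)
11 | (R)-4-benzyl-3-{(2S)-2-(benzyloxy)-3-[2,4-bis(benzyloxy)-6-bromophenyl]propanoyl}-1,3-oxazolidin-2-one | O=C1OC[C@@H](Cc2ccccc2)N1C(=O)[C@@H](OCc1ccccc1)Cc1c(Br)cc(OCc2ccccc2)cc1OCc1ccccc1 | intermediate
12 | lithium (2S)-2-(benzyloxy)-3-[2,4-bis(benzyloxy)-6-bromophenyl]propaneperoxoate | [Li]OOC(=O)[C@@H](OCc1ccccc1)Cc1c(Br)cc(OCc2ccccc2)cc1OCc1ccccc1 | intermediate (not isolated)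
13 | (2S)-2-(benzyloxy)-3-[2,4-bis(benzyloxy)-6-bromophenyl]propanoic acid | OC(=O)[C@@H](OCc1ccccc1)Cc1c(Br)cc(OCc2ccccc2)cc1OCc1ccccc1 | intermediate
14 | (2S)-2-(benzyloxy)-3-[2,4-bis(benzyloxy)-6-bromophenyl]-1-(imidazol-1-yl)propan-1-one | O=C(n1ccnc1)[C@@H](OCc1ccccc1)Cc1c(Br)cc(OCc2ccccc2)cc1OCc1ccccc1 | intermediate (not isolated)
15 | (2S)-2-(benzyloxy)-3-[2,4-bis(benzyloxy)-6-bromophenyl]-N-methoxy-N-methylpropanamide | CON(C)C(=O)[C@@H](OCc1ccccc1)Cc1c(Br)cc(OCc2ccccc2)cc1OCc1ccccc1 | intermediate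
16 | (+)-catechin (2R,3S) | Oc1cc(O)c2c(c1)O[C@H](c1ccc(O)c(O)c1)[C@@H](O)C2 | starting material
17 | 5,7,3',4'-tetra-O-benzyl-(+)-catechin | c1c(OCc3ccccc3)cc(OCc3ccccc3)c2c1O[C@H](c1ccc(OCc3ccccc3)c(OCc3ccccc3)c1)[C@@H](O)C2 | intermediate
18 | sodium 3-alkoxide of 17 | c1c(OCc3ccccc3)cc(OCc3ccccc3)c2c1O[C@H](c1ccc(OCc3ccccc3)c(OCc3ccccc3)c1)[C@@H](O[Na])C2 | intermediate (not isolated)
19 | 3,5,7,3',4'-penta-O-benzyl-(+)-catechin | c1c(OCc3ccccc3)cc(OCc3ccccc3)c2c1O[C@H](c1ccc(OCc3ccccc3)c(OCc3ccccc3)c1)[C@@H](OCc3ccccc3)C2 | intermediate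
20 | 8-bromo-3,5,7,3',4'-penta-O-benzyl-(+)-catechin | Brc1c(OCc3ccccc3)cc(OCc3ccccc3)c2c1O[C@H](c1ccc(OCc3ccccc3)c(OCc3ccccc3)c1)[C@@H](OCc3ccccc3)C2 | intermediate
21 | 8-lithio-3,5,7,3',4'-penta-O-benzyl-(+)-catechin | [Li]c1c(OCc3ccccc3)cc(OCc3ccccc3)c2c1O[C@H](c1ccc(OCc3ccccc3)c(OCc3ccccc3)c1)[C@@H](OCc3ccccc3)C2 | intermediate (not isolated)
22 | 3,5,7,3',4'-penta-O-benzyl-(+)-catechin-8-boronic acid pinacol ester | CC1(C)OB(OC1(C)C)c1c(OCc3ccccc3)cc(OCc3ccccc3)c2c1O[C@H](c1ccc(OCc3ccccc3)c(OCc3ccccc3)c1)[C@@H](OCc3ccccc3)C2 | intermediate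
23 | 1,2-bis(benzyloxy)-4-bromobenzene | Brc1ccc(OCc2ccccc2)c(OCc2ccccc2)c1 | starting material
24 | 1,2-bis(benzyloxy)-4-bromo-5-iodobenzene | Brc1cc(OCc2ccccc2)c(OCc2ccccc2)cc1I | intermediate
25 | 8-[4,5-bis(benzyloxy)-2-bromophenyl]-3,5,7,3',4'-penta-O-benzyl-(+)-catechin | Brc1cc(OCc3ccccc3)c(OCc3ccccc3)cc1-c1c(OCc3ccccc3)cc(OCc3ccccc3)c2c1O[C@H](c1ccc(OCc3ccccc3)c(OCc3ccccc3)c1)[C@@H](OCc3ccccc3)C2 | intermediate
26 | aryllithium from 25 (Li in place of Br) | [Li]c1cc(OCc3ccccc3)c(OCc3ccccc3)cc1-c1c(OCc3ccccc3)cc(OCc3ccccc3)c2c1O[C@H](c1ccc(OCc3ccccc3)c(OCc3ccccc3)c1)[C@@H](OCc3ccccc3)C2 | intermediate (not isolated)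
27 | lithium N-methoxy-N-methyl hemiaminal alkoxide from 26 and 15 (tetrahedral adduct) | [Li]OC(N(C)OC)(c1cc(OCc3ccccc3)c(OCc3ccccc3)cc1-c1c(OCc3ccccc3)cc(OCc3ccccc3)c2c1O[C@H](c1ccc(OCc3ccccc3)c(OCc3ccccc3)c1)[C@@H](OCc3ccccc3)C2)[C@@H](OCc1ccccc1)Cc1c(Br)cc(OCc2ccccc2)cc1OCc1ccccc1 | intermediate (not isolated)
28 | (2S)-2-(benzyloxy)-3-[2,4-bis(benzyloxy)-6-bromophenyl]-1-{4,5-bis(benzyloxy)-2-[penta-O-benzylcatechin-8-yl]phenyl}propan-1-one | O=C(c1cc(OCc3ccccc3)c(OCc3ccccc3)cc1-c1c(OCc3ccccc3)cc(OCc3ccccc3)c2c1O[C@H](c1ccc(OCc3ccccc3)c(OCc3ccccc3)c1)[C@@H](OCc3ccccc3)C2)[C@@H](OCc1ccccc1)Cc1c(Br)cc(OCc2ccccc2)cc1OCc1ccccc1 | intermediate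
29 | (1R,2S)-2-(benzyloxy)-3-[2,4-bis(benzyloxy)-6-bromophenyl]-1-{4,5-bis(benzyloxy)-2-[penta-O-benzylcatechin-8-yl]phenyl}propan-1-ol (anti; key-step precursor) | O[C@H](c1cc(OCc3ccccc3)c(OCc3ccccc3)cc1-c1c(OCc3ccccc3)cc(OCc3ccccc3)c2c1O[C@H](c1ccc(OCc3ccccc3)c(OCc3ccccc3)c1)[C@@H](OCc3ccccc3)C2)[C@@H](OCc1ccccc1)Cc1c(Br)cc(OCc2ccccc2)cc1OCc1ccccc1 | intermediate
30 | deca-O-benzyl ether of the target (key-step product) | c5ccccc5COc1cc(OCc5ccccc5)c2c(c1)O[C@H](c1cc(OCc5ccccc5)c(OCc5ccccc5)cc1-c1c(OCc5ccccc5)cc(OCc5ccccc5)c3c1O[C@H](c1ccc(OCc5ccccc5)c(OCc5ccccc5)c1)[C@@H](OCc5ccccc5)C3)[C@@H](OCc5ccccc5)C2 | intermediate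
31 | (+)-catechin-(6'→8)-(+)-catechin, CNP0353739.1 | Oc1cc(O)c2c(c1)O[C@H](c1cc(O)c(O)cc1-c1c(O)cc(O)c3c1O[C@H](c1ccc(O)c(O)c1)[C@@H](O)C3)[C@@H](O)C2 | target

**Step count**
Total steps: 17. Longest linear sequence: 10 steps (1 → 3 → 4 → 5 → 11 → 13 → 15 → 28 → 29 → 30 → 31).

**Steps most likely to fail**

Step 16. The copper alkoxide of the crowded secondary benzylic alcohol may lose a β-hydride (returning ketone 28 and reducing the C–Br bond) faster than it forms the C–O bond, or the coupling may stall. The fallback sets out from 29: Miyaura borylation of the aryl bromide (Pd(dppf)Cl2, B2pin2, KOAc, dioxane, 90 °C) should give the ring A pinacol boronate F1, and oxidation (NaBO3·4H2O, THF/H2O) the ring A phenol F2. Acid-catalysed cyclodehydration of F2 (catalytic p-TsOH, CH2Cl2, 0 °C) then closes the pyran at O1–C2 through the C2 benzylic cation, which the para benzyloxy group of ring B stabilises. Under thermodynamic control this should favour the 2,3-trans ether, and the fallback comes back to the route at 30.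

Step 13. Protodeboronation of the di-ortho-alkoxy boronate may outpace the hindered transmetalation, or a second coupling at the C–Br bond may intrude. The fallback sets out from 20: the 8-lithio species 21 is transmetalated with ZnCl2 to the arylzinc chloride F3, which should undergo Negishi coupling with 24 at the C–I bond (Pd(PPh3)4, THF, 60 °C). It comes back to the route at 25.

Step 14. Addition of the ortho-arylated aryllithium to the α-branched amide may be slow enough for proton transfer or bromine–lithium scrambling with the aryl bromide of 15 to compete. The fallback sets out from 15: i-Bu2AlH (THF, −78 °C) should give the (S)-2-benzyloxy aldehyde F4. Aryllithium 26 adds to this far more electrophilic carbonyl to give the carbinol F5 as a mixture of C1 epimers. Dess–Martin oxidation converges both epimers and comes back to the route at ketone 28.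

**Further compounds**
F1 | step 16 | (1R,2S)-2-(benzyloxy)-3-[2,4-bis(benzyloxy)-6-(4,4,5,5-tetramethyl-1,3,2-dioxaborolan-2-yl)phenyl]-1-{4,5-bis(benzyloxy)-2-[penta-O-benzylcatechin-8-yl]phenyl}propan-1-ol | O[C@H](c1cc(OCc3ccccc3)c(OCc3ccccc3)cc1-c1c(OCc3ccccc3)cc(OCc3ccccc3)c2c1O[C@H](c1ccc(OCc3ccccc3)c(OCc3ccccc3)c1)[C@@H](OCc3ccccc3)C2)[C@@H](OCc1ccccc1)Cc1c(B2OC(C)(C)C(C)(C)O2)cc(OCc2ccccc2)cc1OCc1ccccc1
F2 | step 16 | (1R,2S)-2-(benzyloxy)-3-[2,4-bis(benzyloxy)-6-hydroxyphenyl]-1-{4,5-bis(benzyloxy)-2-[penta-O-benzylcatechin-8-yl]phenyl}propan-1-ol | O[C@H](c1cc(OCc3ccccc3)c(OCc3ccccc3)cc1-c1c(OCc3ccccc3)cc(OCc3ccccc3)c2c1O[C@H](c1ccc(OCc3ccccc3)c(OCc3ccccc3)c1)[C@@H](OCc3ccccc3)C2)[C@@H](OCc1ccccc1)Cc1c(O)cc(OCc2ccccc2)cc1OCc1ccccc1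
F3 | step 13 | [3,5,7,3',4'-penta-O-benzyl-(+)-catechin-8-yl]zinc chloride | Cl[Zn]c1c(OCc3ccccc3)cc(OCc3ccccc3)c2c1O[C@H](c1ccc(OCc3ccccc3)c(OCc3ccccc3)c1)[C@@H](OCc3ccccc3)C2
F4 | step 14 | (2S)-2-(benzyloxy)-3-[2,4-bis(benzyloxy)-6-bromophenyl]propanal | O=C[C@@H](OCc1ccccc1)Cc1c(Br)cc(OCc2ccccc2)cc1OCc1ccccc1
F5 | step 14 | (2S)-2-(benzyloxy)-3-[2,4-bis(benzyloxy)-6-bromophenyl]-1-{4,5-bis(benzyloxy)-2-[penta-O-benzylcatechin-8-yl]phenyl}propan-1-ol, mixture of C1 epimers | OC(c1cc(OCc3ccccc3)c(OCc3ccccc3)cc1-c1c(OCc3ccccc3)cc(OCc3ccccc3)c2c1O[C@H](c1ccc(OCc3ccccc3)c(OCc3ccccc3)c1)[C@@H](OCc3ccccc3)C2)[C@@H](OCc1ccccc1)Cc1c(Br)cc(OCc2ccccc2)cc1OCc1ccccc1
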